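A direct plan would join two preformed, O-methylated rings: 2,4,6-trimethoxytoluene A1 would be brominated to A2 and, in a second portion, formylated to aldehyde A3. The N–H hydrazone A4 of A3 would be coupled with A2 (Ni(cod)2/PMe3, loss of N2) to diarylmethane A5, which would be acetylated on both rings to A6 and then demethylated six times.
Its weakest steps would be:
- **The Ar–CH2 bond formation by denitrogenative hydrazone/aryl bromide coupling.** It would have to join two di-ortho-methoxy partners, which this reaction type has not been shown to tolerate. Oxidative addition into the electron-rich, hindered bromide A2 would be slow, so azine formation and plain reduction of A4 would compete.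
- **The closing sixfold ether cleavage of A6 with excess BBr3.** It would expose the finished, acid-labile diarylmethane to a strong Lewis acid and HBr, risking ipso-protonation and loss or scrambling of the CH2 bridge. Six methyl ethers would be carried through the whole plan only to be removed.
- **The double Friedel–Crafts acetylation of A5.** It would have to hit the one crowded position on each ring without ipso-attack at the bridge or ether cleavage. The plan would also make two identical halves by two different functionalisations, a run-up the symmetry does not require.

**Retrosynthetic overview**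
- Ring numbering follows the diphenylmethane name: C1 carries the CH2 bridge, C3 the acetyl group, C5 the methyl group, C2/C4/C6 the OH groups. The three C–OH carbons and the acetyl C=O alternate with C1, C3 and C5 as in a tetraketide, so both rings are cut at C2–C3 (retro-Claisen) and the target opens to one acyclic bis(triketo ester) 7.
- 7 is built two-directionally around the future bridge. Formaldehyde 2 links two molecules of ethyl 3-oxopentanoate 1 (bridge CH2, C1, C2, C5, C6 and the 5-methyl group of both rings). Both γ-carbons of the product 4 then take up diketene 5 (C3, C4 and the acetyl group).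
- No ring exists before the last step; both benzene rings are closed there, together, by a twofold Claisen condensation.
- By design there is no Ar–CH2 coupling of crowded arenes (the bridge is an sp3–sp3 bond made on a β-keto ester), no O-protecting group and no Lewis acid on the finished diarylmethane, and the symmetry is used from the first step.

Key step: step 3

Remark: 4, 7 and 8 would be handled as mixtures of diastereomers and keto–enol tautomers (7 crude); all their stereocentres are epimerisable and are erased in step 3, and the target is achiral.

Step 1
Reactants: 1 ethyl 3-oxopentanoate (2.0 equiv); 2 formaldehyde (37% aqueous solution, 1.0 equiv)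
Product: 4 diethyl 2,4-dipropanoylpentanedioate, via methylidene keto ester 3 (not isolated)
Conditions: piperidine (5 mol%), EtOH, 0 °C → rt
Reagents that add atoms: none
Why: Knoevenagel condensation of formaldehyde at the only CH2 of 1 that lies between two carbonyl groups gives 3, and Michael addition of a second molecule of 1 should give the methylene-bis(β-keto ester) 4; catalytic amine at or below rt should leave the 1,5-diketone short of intramolecular aldol condensation, and the two stereocentres are not controlled.

Step 2
Reactants: 4 diethyl 2,4-dipropanoylpentanedioate; 5 diketene (4-methylideneoxetan-2-one, 2.1 equiv)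
Product: 7 diethyl 2,4-bis(2-methyl-3,5-dioxohexanoyl)pentanedioate, via tetralithium tetraanion 6 (not isolated)
Conditions: LiN(i-Pr)2 (LDA, 4.4 equiv), THF, −78 → 0 °C; 5, −78 °C; then 1 M HCl, −78 → 0 °C
Reagents that add atoms: none
Why: Proposed new method: LiN(i-Pr)2 removes first the α-proton between ester and ketone and then a proton of the only γ-position (the propanoyl CH2) of each half, and the γ-carbanions of 6, its most nucleophilic sites, should open the strained β-lactone of diketene at the acyl carbon, which delivers the whole acetoacetyl unit and releases it as an enolate that relaxes to the β-diketonate, so that an acylated arm cannot protonate unreacted carbanion and one equivalent of diketene per arm suffices; the closest known reaction types are the Claisen-type γ-acylation of β-keto ester dianions with esters or N-methoxy-N-methylamides and the C-acetoacetylation of sodium enolates of β-dicarbonyl compounds by diketene; the two new stereocentres are epimerisable and not controlled.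

Step 3
Reactants: 7 diethyl 2,4-bis(2-methyl-3,5-dioxohexanoyl)pentanedioate
Product: 9 target 3,3'-diacetyl-2,2',4,4',6,6'-hexahydroxy-5,5'-dimethyldiphenylmethane, via half-cyclised keto ester 8 (not isolated)
Conditions: KOH (2 M aq, degassed), 0 °C → rt, argon; then 2 M HCl, 0 °C
Reagents that add atoms: none
Why: Twofold polyketide-type Claisen (Dieckmann-type) condensation: in each arm the C4 methylene of the 2-methyl-3,5-dioxohexanoyl unit, present as the β-diketone enolate, attacks the ester carbonyl, ethoxide leaves, and the cyclohexane-1,3,5-trione enolises at once to the acylphloroglucinol, whose deprotonation makes the step irreversible (first arm to 8, second arm to 9). The closest known reaction type is the hydroxide-induced Claisen cyclisation of 3,5,7-triketo esters to acylphloroglucinols, the laboratory counterpart of the biosynthetic folding of a tetraketide. Each carbocycle closes in the 6-(enolexo)-exo-trig mode and forms the C2–C3 bond of its benzene ring, and the two closures are independent, because the same carbon would need an eight-membered ring to reach the ester of the other arm. No stereocentre is formed, and the four epimerisable centres of 7 vanish on aromatisation. The selectivity needed is Claisen over aldol closure and the substrate secures it: the aldol mode that usually competes (ester α-carbon onto the terminal ketone) would make a quaternary carbon that bears the bridge and the ester, cannot aromatise and can only revert, whereas the attacking C4 methylene is the one carbon that is doubly activated and six atoms from an ester. The substitution pattern follows from the chain alone: ester carbon → C2–OH, its α-carbon → C1 with the bridge, the two ketone carbons → C6–OH and C4–OH, the methyl-bearing carbon → C5, the attacking carbon → C3 with its acetyl group.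

**Compound list**
1 | ethyl 3-oxopentanoate | CCC(=O)CC(=O)OCC | starting material
2 | formaldehyde | C=O | starting material
3 | ethyl 2-methylidene-3-oxopentanoate (formed in the flask in step 1) | CCC(=O)C(=C)C(=O)OCC | intermediate
4 | diethyl 2,4-dipropanoylpentanedioate (mixture of diastereomers) | CCOC(=O)C(CC(C(=O)OCC)C(=O)CC)C(=O)CC | intermediate
5 | diketene (4-methylideneoxetan-2-one) | C=C1CC(=O)O1 | starting material
6 | tetralithium tetraanion of 4, deprotonated at both ester α-carbons and both propanoyl CH2 carbons (formed in the flask in step 2) | CCOC(=O)[C-](C[C-](C(=O)OCC)C(=O)[CH-]C)C(=O)[CH-]C.[Li+].[Li+].[Li+].[Li+] | intermediate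
7 | diethyl 2,4-bis(2-methyl-3,5-dioxohexanoyl)pentanedioate (mixture of diastereomers and enol forms) | CCOC(=O)C(CC(C(=O)OCC)C(=O)C(C)C(=O)CC(C)=O)C(=O)C(C)C(=O)CC(C)=O | intermediate
8 | ethyl 2-[(3-acetyl-2,4,6-trihydroxy-5-methylphenyl)methyl]-4-methyl-3,5,7-trioxooctanoate (formed in the flask in step 3) | CCOC(=O)C(Cc1c(O)c(C)c(O)c(C(C)=O)c1O)C(=O)C(C)C(=O)CC(C)=O | intermediate
9 | 3,3'-diacetyl-2,2',4,4',6,6'-hexahydroxy-5,5'-dimethyldiphenylmethane (CNP0190887.0, achiral) | CC(=O)c1c(O)c(C)c(O)c(Cc2c(O)c(C)c(O)c(C(C)=O)c2O)c1O | target

Total step count: 3. Longest linear sequence: 3 steps.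

**Steps most likely to fail (the route has three steps; riskiest first)**

Step 2. The γ-carbanions may deprotonate diketene and start its anionic oligomerisation instead of opening the lactone, the α-enolates may be acylated on oxygen, or the acylation may stop after one arm. The fallback uses known chemistry, sets out from 4 and comes back at 7. Commercial ethyl 2-(2-methyl-1,3-dioxolan-2-yl)acetate F1 would be converted with MeNHOMe·HCl and i-PrMgCl (THF, −20 °C) into N-methoxy-N-methyl-2-(2-methyl-1,3-dioxolan-2-yl)acetamide F2. The tetraanion 6, made from 4 as above, would be acylated with F2 (Weinreb ketone synthesis; the chelated adduct holds until the quench, so no acidic ketone meets unreacted carbanion). This would give diethyl 2,4-bis[2-methyl-4-(2-methyl-1,3-dioxolan-2-yl)-3-oxobutanoyl]pentanedioate F3. 2 M HCl in THF at rt would then remove both dioxolanes and return to 7.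

Step 3. Saponification of the esters or hydrolytic cleavage of the β-diketone units may outrun ring closure. The terminal acetyl CH3 may close onto the ketone next to the ester α-carbon (aldol, resorcinol-type ring). The methyl-bearing carbon may add reversibly to the ester of the other arm. The fallback sets out from 7 and comes back at 9. DBU in toluene at reflux would lactonise each 3,5-diketo ester arm to 3,3'-methylenebis[4-hydroxy-5-methyl-6-(2-oxopropyl)-2H-pyran-2-one] F4, a masked polyketide whose ester carbon is protected against hydrolysis. Mg(OMe)2 in MeOH at reflux would reopen both lactones to the magnesium chelate of dimethyl 2,4-bis(2-methyl-3,5-dioxohexanoyl)pentanedioate F5. In this chelate the metal holds the triketone folded and the ester free, so it would close by the same Claisen condensation to 9 after acidic work-up.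

Step 1. The 1,5-diketone 4 may go on to an intramolecular aldol condensation (cyclohexenone formation), or oligomeric Michael products may form. The fallback does not set out from a numbered compound but from commercial tetraethyl propane-1,1,3,3-tetracarboxylate F6, which already holds the bridge, and comes back at 4. Half-saponification (KOH, 2 equiv, EtOH, rt; one ester of each malonate unit) would give 2,4-bis(ethoxycarbonyl)pentanedioic acid F7. Decarboxylative C-acylation of its magnesium salt with propanoyl chloride (MgCl2, Et3N, MeCN; then aq HCl) would give 4 without any amine/aldehyde equilibrium.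

**Further compounds**
F1 | step 2 | ethyl 2-(2-methyl-1,3-dioxolan-2-yl)acetate | CCOC(=O)CC1(C)OCCO1
F2 | step 2 | N-methoxy-N-methyl-2-(2-methyl-1,3-dioxolan-2-yl)acetamide | CON(C)C(=O)CC1(C)OCCO1
F3 | step 2 | diethyl 2,4-bis[2-methyl-4-(2-methyl-1,3-dioxolan-2-yl)-3-oxobutanoyl]pentanedioate | CCOC(=O)C(CC(C(=O)OCC)C(=O)C(C)C(=O)CC1(C)OCCO1)C(=O)C(C)C(=O)CC1(C)OCCO1
F4 | step 3 | 3,3'-methylenebis[4-hydroxy-5-methyl-6-(2-oxopropyl)-2H-pyran-2-one] | CC(=O)CC1=C(C)C(O)=C(CC2=C(O)C(C)=C(CC(C)=O)OC2=O)C(=O)O1
F5 | step 3 | dimethyl 2,4-bis(2-methyl-3,5-dioxohexanoyl)pentanedioate | COC(=O)C(CC(C(=O)OC)C(=O)C(C)C(=O)CC(C)=O)C(=O)C(C)C(=O)CC(C)=O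
F6 | step 1 | tetraethyl propane-1,1,3,3-tetracarboxylate | CCOC(=O)C(CC(C(=O)OCC)C(=O)OCC)C(=O)OCC
F7 | step 1 | 2,4-bis(ethoxycarbonyl)pentanedioic acid | CCOC(=O)C(CC(C(=O)O)C(=O)OCC)C(=O)O
A1 | direct plan | 2,4,6-trimethoxytoluene | Cc1c(OC)cc(OC)cc1OC
A2 | direct plan | 3-bromo-2,4,6-trimethoxytoluene | Cc1c(OC)cc(OC)c(Br)c1OC
A3 | direct plan | 2,4,6-trimethoxy-3-methylbenzaldehyde | Cc1c(OC)cc(OC)c(C=O)c1OC
A4 | direct plan | (E)-[(2,4,6-trimethoxy-3-methylphenyl)methylidene]hydrazine | Cc1c(OC)cc(OC)c(/C=N/N)c1OC
A5 | direct plan | bis(2,4,6-trimethoxy-3-methylphenyl)methane | Cc1c(OC)cc(OC)c(Cc2c(OC)cc(OC)c(C)c2OC)c1OC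
A6 | direct plan | 3,3'-diacetyl-2,2',4,4',6,6'-hexamethoxy-5,5'-dimethyldiphenylmethane | CC(=O)c1c(OC)c(C)c(OC)c(Cc2c(OC)c(C)c(OC)c(C(C)=O)c2OC)c1OC
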